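Start from noon. Sunday's flask has noon's charges, all in at the start. Noon read 22.3 % at 3.00 h and 22.3 % at 4.00 h, so we take its flat end for Sunday's, with no correction. Thursday's and Friday's differ from that flask by one feed each, so for them we reckon the correction and nothing else.

| flask | starting material | coupling partner | second reagent | third reagent | remark | time |
|---|---|---|---|---|---|---|
| noon | 0.18 M | 0.18 M | 0.162 M | 0.090 M | run made earlier |  |
| spring | 0.090 M | 0.18 M | 0.162 M | 0.090 M | run made earlier |  |
| summer | 0.14 M | 0.18 M | 0.162 M | 0.090 M | run made earlier |  |
| Thursday's | 0.18 M | 0.180 M (fed, over 50 min) | 0.162 M | 0.0900 M | all else is in the flask from the start; the feed brings no volume worth counting | 4.0 h |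
| Friday's | 0.18 M | 0.180 M | 0.162 M | 0.0900 M (fed, over 50 min) | all else is in the flask from the start; the feed brings no volume worth counting | 4.0 h |
| Sunday's | 0.18 M | 0.180 M | 0.162 M | 0.0900 M | everything together at the start | 4.0 h |

| run | time / h | target / % |
|---|---|---|
| noon | 0.250 | 5.5 |
| noon | 0.833 | 16.9 |
| noon | 1.33 | 20.1 |
| noon | 2.00 | 21.8 |
| noon | 3.00 | 22.3 |
| noon | 4.00 | 22.3 |
| spring | 0.333 | 9.6 |
| spring | 1.00 | 23.1 |
| spring | 1.50 | 25.6 |
| spring | 2.50 | 27.1 |
| spring | 4.00 | 26.8 |
| spring | 5.00 | 26.7 |
| summer | 0.417 | 11.0 |
| summer | 0.667 | 17.0 |
| summer | 1.00 | 20.8 |
| summer | 2.00 | 24.6 |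
| summer | 3.00 | 26.2 |
| summer | 5.00 | 26.0 |

(readings scatter by 0.3 percentage points)



1. the flask with the highest amount of target, in percent of the starting material charged ("all alike" if they lie within 1.5 percentage points) (Thursday's / Friday's / Sunday's / all alike)
2. final target, as a percentage of the starting material charged, in Thursday's
3. final target, as a percentage of the starting material charged, in Friday's
4. final target, as a percentage of the starting material charged, in Sunday's

The simulated runs give the size of the correction. Spring had half of noon's starting material, so the second reagent per starting material stood at twice noon's ratio, and the coupling partner and third reagent moved the same way. Spring ended higher, at 26.7 %. We call the difference the doubling gain g, the points of final target, in percent of the starting material charged, by which spring's last reading stood above noon's with the reagent charges held: 4.4 percentage points.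

Now the feed. Noon held 75.8 % of its final target at 0.833 h, the length of the feed. Over that time a steady feed has delivered, on average, half of its charge. So each feed runs the spring comparison backwards for the fed reagent, and we take g off noon's end: 17.9 % for Thursday's and for Friday's. This is rough, since spring raised the ratio of each reagent to starting material for its whole run, and a feed lowers the ratio of one reagent during 50 min. Still, g exceeds the margin, so we expect Sunday's highest.

The forecast gave 17 %, 25 % and 22.3 % for Thursday's, Friday's and Sunday's, with Friday's highest, since feeding the third reagent “keeps the active intermediate dilute”, and there it parts from our reckoning.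

Thursday's gave 16.4 %, Friday's 19.5 % and Sunday's 22.7 %, so Sunday's is highest.

    starting material + coupling partner → intermediate A (k = 0.230 L mol⁻¹ min⁻¹)
    second reagent + intermediate A → intermediate B (k = 1.10 L mol⁻¹ min⁻¹)
    third reagent + intermediate B → target (k = 0.760 L mol⁻¹ min⁻¹)
    starting material + second reagent → side product (k = 0.200 L mol⁻¹ min⁻¹)
    intermediate B → decomposed reagent (k = 0.0320 min⁻¹)
    target ⇌ isomer of the product (K = 0.390, k = 0.0300 min⁻¹)

Sunday's stood 3.2 points above Friday's and 6.3 points above Thursday's, against our g of 4.4 points. In Sunday's the selectivity factor at the start was 1.3, coupling step over side step. In Thursday's, while coupling partner came in, side product reached 50.0 % by 0.833 h and target 7.38 %, which is 45.0 % of its final amount against noon's 75.8 %. In Friday's, as the feed of third reagent ended, intermediate B stood at 7.91 % at 0.833 h, and decomposed reagent stood at 27.7 % at 4.00 h, against 23.3 % in Sunday's.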